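**Plan**
Cuts, in order: the C8 ester C–O, the C1/C10 epoxide oxygen, C11=C13 and the C3 benzoate; then C4–C15 and H–C5; then the ring bond C5–C6; then C7–C11 and C9–C10.
Enabling feature: the Z C4=C5 alkene between the C3 and C6 carbinols of the ten-membered ring is the syn hydromethylation product of a C4≡C5 ring alkyne, so the ring can be closed by adding an alkynyl C5 to a C6 aldehyde.
Forward: vinyl iodide 11 (C1–C5, C10, C14) and epoxy ester 13 (C6–C9) are joined at C9–C10, bromoacetate 17 adds C11–C12 at C7, and the open chain 23 is closed to the ten-membered carbocycle at C5–C6.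
Then methyl C15 is added across the ring alkyne, the γ-lactone (O6–C12) is closed, C13 is installed, and the C8 ester and the C1/C10 epoxide come last.
Stereochemistry: C3 and C8 from chiral-pool epoxides; C7 from C8 (chelated anti alkylation); C6 from C7 (ring closure); E C1=C10 from syn hydrozirconation; Z C4=C5 from syn carbometalation in the ring.
The C1/C10 epoxide comes from peripheral peracid attack on the macrocycle, the epoxyangelate from a Sharpless epoxidation.

Key step: step 15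

Remark: germacrane numbering (ring C1–C10, lactone carbons C11–C13, C14 on C10, C15 on C4) is used for every intermediate, and (S)-4-methoxybenzyl glycidyl ether 1 is assumed to be purchasable (otherwise one step from (R)-glycidol).

**Route**

Step 1
Reactants: 1 (S)-2-{[(4-methoxybenzyl)oxy]methyl}oxirane; 2 1-propynyllithium
Product: 3 (2S)-1-[(4-methoxybenzyl)oxy]hex-4-yn-2-ol
Conditions: BF3·OEt2, THF, −78 °C
Reagents that add atoms: none
Why: Yamaguchi–Hirao alkynylation, in which the BF3-activated terminal epoxide is opened at its CH2 terminus by the acetylide, so the C3 configuration of the glycidyl ether is carried over untouched.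

Step 2
Reactants: 3 (2S)-1-[(4-methoxybenzyl)oxy]hex-4-yn-2-ol
Product: 4 triethyl{[(2S)-1-[(4-methoxybenzyl)oxy]hex-4-yn-2-yl]oxy}silane
Conditions: Et3SiCl, imidazole, DMF, 0 °C → rt
Reagents that add atoms: chlorotriethylsilane, CC[Si](Cl)(CC)CC
Why: imidazole-promoted silylation of a secondary alcohol; the TES ether tolerates organometallics, base and DDQ and leaves later under mild acid.

Step 3
Reactants: 4 triethyl{[(2S)-1-[(4-methoxybenzyl)oxy]hex-4-yn-2-yl]oxy}silane
Product: 6 triethyl{[(2S,4E)-5-iodo-1-[(4-methoxybenzyl)oxy]hex-4-en-2-yl]oxy}silane, via alkenylzirconocene chloride 5 (not isolated)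
Conditions: Cp2Zr(H)Cl (2.5 equiv), THF, 50 °C; then I2, THF, 0 °C
Reagents that add atoms: iodine, II
Why: syn hydrozirconation with excess Cp2Zr(H)Cl equilibrates zirconium to the less hindered, methyl-bearing alkyne carbon (C10), and iodinolysis with retention gives the E iodide that fixes the C1=C10 geometry.

Step 4
Reactants: 6 triethyl{[(2S,4E)-5-iodo-1-[(4-methoxybenzyl)oxy]hex-4-en-2-yl]oxy}silane
Product: 7 (2S,4E)-5-iodo-2-(triethylsilyloxy)hex-4-en-1-ol
Conditions: DDQ, CH2Cl2/pH 7 buffer, 0 °C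
Reagents that add atoms: none
Why: oxidative cleavage of the PMB ether by hydride abstraction with DDQ, to which the silyl ether and the vinyl iodide are inert.

Step 5
Reactants: 7 (2S,4E)-5-iodo-2-(triethylsilyloxy)hex-4-en-1-ol
Product: 8 (2S,4E)-5-iodo-2-(triethylsilyloxy)hex-4-enal
Conditions: Dess–Martin periodinane, pyridine, CH2Cl2, 0 °C → rt
Reagents that add atoms: none
Why: Dess–Martin oxidation under buffered conditions, which should give the α-silyloxy aldehyde without epimerisation.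

Step 6
Reactants: 8 (2S,4E)-5-iodo-2-(triethylsilyloxy)hex-4-enal
Product: 9 triethyl{[(3S,5E)-6-iodohept-5-en-1-yn-3-yl]oxy}silane
Conditions: dimethyl (1-diazo-2-oxopropyl)phosphonate, K2CO3, MeOH, 0 °C → rt
Reagents that add atoms: dimethyl (1-diazo-2-oxopropyl)phosphonate, COP(=O)(OC)C(=[N+]=[N-])C(C)=O
Why: Ohira–Bestmann (Seyferth–Gilbert) homologation turns the aldehyde into the C4≡C5 terminal alkyne under carbonate/methanol conditions that α-silyloxy aldehydes normally survive with their configuration intact.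

Step 7
Reactants: 9 triethyl{[(3S,5E)-6-iodohept-5-en-1-yn-3-yl]oxy}silane
Product: 11 triethyl{[(3S,5E)-6-iodo-1-(trimethylsilyl)hept-5-en-1-yn-3-yl]oxy}silane, via lithium acetylide 10 (not isolated)
Conditions: LiN(SiMe3)2, THF, −78 °C; then Me3SiCl
Reagents that add atoms: chlorotrimethylsilane, C[Si](C)(C)Cl
Why: deprotonation and C-silylation of the terminal alkyne masks the acidic C–H before the iodine–lithium exchange of step 9.

Step 8
Reactants: 12 ethyl (3S)-4-chloro-3-hydroxybutanoate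
Product: 13 ethyl [(2S)-oxiran-2-yl]acetate
Conditions: Ag2O, DME, 60 °C
Reagents that add atoms: none
Why: Ag2O-assisted intramolecular Williamson etherification of the chlorohydrin under non-basic conditions, which avoids β-elimination of the ester and leaves the C8 centre untouched.

Step 9
Reactants: 11 triethyl{[(3S,5E)-6-iodo-1-(trimethylsilyl)hept-5-en-1-yn-3-yl]oxy}silane; 13 ethyl [(2S)-oxiran-2-yl]acetate
Product: 16 ethyl (3R,5E,8S)-3-hydroxy-5-methyl-8-(triethylsilyloxy)-10-(trimethylsilyl)dec-5-en-9-ynoate, via alkenyllithium 14 (not isolated), via alkenylmagnesium bromide 15 (not isolated)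
Conditions: t-BuLi (2.1 equiv), Et2O, −78 °C; MgBr2·OEt2; then 13, CuI (10 mol %), THF, −40 → −20 °C
Reagents that add atoms: none
Why: iodine–lithium exchange with retention, transmetalation to magnesium and CuI-catalysed SN2 opening of the terminal epoxide at C9 (as known for vinyl Grignard reagents and this epoxy ester) forge C9–C10 and give the β-hydroxy ester with C8 and the E alkene unchanged.

Step 10
Reactants: 16 ethyl (3R,5E,8S)-3-hydroxy-5-methyl-8-(triethylsilyloxy)-10-(trimethylsilyl)dec-5-en-9-ynoate; 17 tert-butyl bromoacetate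
Product: 19 4-tert-butyl 1-ethyl (2R)-2-[(1R,3E,6S)-1-hydroxy-3-methyl-6-(triethylsilyloxy)-8-(trimethylsilyl)oct-3-en-7-yn-1-yl]butanedioate, via dilithium dianion 18 (not isolated)
Conditions: LiN(i-Pr)2 (2.2 equiv), THF, −78 → −20 °C; then 17, DMPU, −78 → −40 °C
Reagents that add atoms: none
Why: Fráter–Seebach alkylation, in which the lithium-chelated alkoxide–enolate is attacked by the bromoacetate on the face away from the C8 substituent, setting C7 anti to the C8 oxygen; the tert-butyl ester keeps the γ-alkoxide from lactonising.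

Step 11
Reactants: 19 4-tert-butyl 1-ethyl (2R)-2-[(1R,3E,6S)-1-hydroxy-3-methyl-6-(triethylsilyloxy)-8-(trimethylsilyl)oct-3-en-7-yn-1-yl]butanedioate
Product: 20 4-tert-butyl 1-ethyl (2R)-2-[(1R,3E,6S)-1-(tert-butyldimethylsilyloxy)-3-methyl-6-(triethylsilyloxy)-8-(trimethylsilyl)oct-3-en-7-yn-1-yl]butanedioate
Conditions: t-BuMe2SiOTf, 2,6-lutidine, CH2Cl2, −78 °C
Reagents that add atoms: tert-butyldimethylsilyl trifluoromethanesulfonate, CC(C)(C)[Si](C)(C)OS(=O)(=O)C(F)(F)F
Why: silyl triflate silylation of the hindered secondary alcohol at low temperature, where the tert-butyl ester is stable.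

Step 12
Reactants: 20 4-tert-butyl 1-ethyl (2R)-2-[(1R,3E,6S)-1-(tert-butyldimethylsilyloxy)-3-methyl-6-(triethylsilyloxy)-8-(trimethylsilyl)oct-3-en-7-yn-1-yl]butanedioate
Product: 21 4-tert-butyl 1-ethyl (2R)-2-[(1R,3E,6S)-1-(tert-butyldimethylsilyloxy)-8-iodo-3-methyl-6-(triethylsilyloxy)oct-3-en-7-yn-1-yl]butanedioate
Conditions: N-iodosuccinimide, AgNO3 (20 mol %), DMF, rt, dark
Reagents that add atoms: N-iodosuccinimide, O=C1CCC(=O)N1I
Why: silver-catalysed iododesilylation, in which AgNO3 activates the alkynyl C–Si bond and N-iodosuccinimide delivers iodine, a standard one-step route from alkynylsilanes to 1-iodoalkynes that spares alkenes, esters and silyl ethers.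

Step 13
Reactants: 21 4-tert-butyl 1-ethyl (2R)-2-[(1R,3E,6S)-1-(tert-butyldimethylsilyloxy)-8-iodo-3-methyl-6-(triethylsilyloxy)oct-3-en-7-yn-1-yl]butanedioate
Product: 22 tert-butyl (3S,4R,6E,9S)-4-(tert-butyldimethylsilyloxy)-3-(hydroxymethyl)-11-iodo-6-methyl-9-(triethylsilyloxy)undec-6-en-10-ynoate
Conditions: i-Bu2AlH (2.3 equiv), CH2Cl2, −78 °C; aq. potassium sodium tartrate
Reagents that add atoms: none
Why: chemoselective hydride reduction, since at −78 °C i-Bu2AlH reduces the ethyl ester to the C6 primary alcohol much faster than the tert-butyl ester and does not hydroaluminate the iodoalkyne.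

Step 14
Reactants: 22 tert-butyl (3S,4R,6E,9S)-4-(tert-butyldimethylsilyloxy)-3-(hydroxymethyl)-11-iodo-6-methyl-9-(triethylsilyloxy)undec-6-en-10-ynoate
Product: 23 tert-butyl (3R,4R,6E,9S)-4-(tert-butyldimethylsilyloxy)-3-formyl-11-iodo-6-methyl-9-(triethylsilyloxy)undec-6-en-10-ynoate
Conditions: Dess–Martin periodinane, pyridine, CH2Cl2, 0 °C
Reagents that add atoms: none
Why: buffered Dess–Martin oxidation should give the α-branched, β-silyloxy C6 aldehyde without epimerisation at C7 or β-elimination; it is used at once.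

Step 15
Reactants: 23 tert-butyl (3R,4R,6E,9S)-4-(tert-butyldimethylsilyloxy)-3-formyl-11-iodo-6-methyl-9-(triethylsilyloxy)undec-6-en-10-ynoate
Product: 25 tert-butyl 2-[(1S,2S,5S,7E,10R)-10-(tert-butyldimethylsilyloxy)-2-hydroxy-8-methyl-5-(triethylsilyloxy)cyclodec-7-en-3-yn-1-yl]acetate, via alkynylchromium dichloride 24 (not isolated)
Conditions: CrCl2 (6 equiv), NiCl2 (1 mol %), THF, 25 °C, 2 mM (slow addition of 23)
Reagents that add atoms: none
Why: divalent chromium reduces the trace NiCl2 to zerovalent nickel, which inserts into the C5–I bond; transmetalation gives an alkynyl species of trivalent chromium that adds irreversibly to the C6 aldehyde under neutral conditions, so the epimerisable β-silyloxy aldehyde, both silyl ethers and the ester survive. The closest known reaction type is the Nozaki–Hiyama–Kishi alkynyl iodide–aldehyde cyclisation used to close ten-membered enediyne carbocycles. The ten-membered ring closes by intramolecular 1,2-addition (10-exo-trig at the carbonyl), the C3–C4≡C5–C6 unit being spanned with only modest bending of the alkyne and the E C1=C10 alkene removing rotors from the chain. The new C6 stereocentre is controlled by C7: in the Felkin–Anh arrangement the alkynyl group enters opposite the C8 branch, and in the ring-constrained alternative the chromium-bound oxygen takes the open sector between H7 and C11, both leading to the 6,7-relationship of the trans-lactone. The step needs cyclisation over oligomerisation and aldehyde over ester selectivity; high dilution with slow addition should secure the first and the inherent carbonyl selectivity of organochromium reagents the second.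

Step 16
Reactants: 25 tert-butyl 2-[(1S,2S,5S,7E,10R)-10-(tert-butyldimethylsilyloxy)-2-hydroxy-8-methyl-5-(triethylsilyloxy)cyclodec-7-en-3-yn-1-yl]acetate
Product: 27 tert-butyl 2-[(1S,2R,3Z,5S,7E,10R)-10-(tert-butyldimethylsilyloxy)-2-hydroxy-4,8-dimethyl-5-(triethylsilyloxy)cyclodeca-3,7-dien-1-yl]acetate, via alkenylmagnesium alkoxide 26 (not isolated)
Conditions: MeMgBr (5 equiv), Fe(acac)3 (20 mol %), THF, −78 → 0 °C; aq. NH4Cl
Reagents that add atoms: methylmagnesium bromide, C[Mg]Br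
Why: alkoxide-directed iron-catalysed carbomagnesiation of a propargylic alcohol, in which the C6 magnesium alkoxide steers syn addition of methyl to the distal carbon C4 and metal to C5, and protonation gives the trisubstituted alkene, which a syn addition to a ring alkyne can only deliver as the ring-cis (Z) isomer; the silylated C3 oxygen cannot direct.

Step 17
Reactants: 27 tert-butyl 2-[(1S,2R,3Z,5S,7E,10R)-10-(tert-butyldimethylsilyloxy)-2-hydroxy-4,8-dimethyl-5-(triethylsilyloxy)cyclodeca-3,7-dien-1-yl]acetate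
Product: 30 (3S,6R,7S,8R)-8-(tert-butyldimethylsilyloxy)-3-hydroxy-13-norgermacra-1(10)E,4Z-dien-12,6-olide, via silyl ester 28 (not isolated), via dihydroxy acid 29 (not isolated)
Conditions: Me3SiOTf, 2,6-lutidine, CH2Cl2, 0 °C → rt; then MeOH, PPTS, rt
Reagents that add atoms: none
Why: silyl triflate cleavage of the tert-butyl ester (loss of isobutene) followed by acidic methanolysis frees the acid and the C3 and C6 hydroxyls, and the γ-hydroxy acid lactonises onto O6, the only hydroxyl that can reach C12 in a five-membered ring, while the C8 TBS ether withstands PPTS.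

Step 18
Reactants: 30 (3S,6R,7S,8R)-8-(tert-butyldimethylsilyloxy)-3-hydroxy-13-norgermacra-1(10)E,4Z-dien-12,6-olide
Product: 31 (3S,6R,7S,8R)-3-benzoyloxy-8-(tert-butyldimethylsilyloxy)-13-norgermacra-1(10)E,4Z-dien-12,6-olide
Conditions: BzCl, pyridine, DMAP (cat.), CH2Cl2, 0 °C → rt
Reagents that add atoms: benzoyl chloride, O=C(Cl)c1ccccc1
Why: DMAP-catalysed acylation of the only free hydroxyl (C3).

Step 19
Reactants: 31 (3S,6R,7S,8R)-3-benzoyloxy-8-(tert-butyldimethylsilyloxy)-13-norgermacra-1(10)E,4Z-dien-12,6-olide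
Product: 33 (3S,6R,7S,8R)-3-benzoyloxy-8-(tert-butyldimethylsilyloxy)-13-(dimethylamino)germacra-1(10)E,4Z-dien-12,6-olide (C11 epimers), via lithium enolate 32 (not isolated)
Conditions: LiN(SiMe3)2, THF, −78 °C; then CH2=NMe2+ I−, −78 → 0 °C
Reagents that add atoms: N,N-dimethylmethyleneiminium iodide, C=[N+](C)C.[I-]
Why: Mannich reaction of the lithium lactone enolate with Eschenmoser's salt; the silylamide base is non-nucleophilic toward the benzoate, C7 carries no β-leaving group, and the new C11 centre is erased in the next step.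

Step 20
Reactants: 33 (3S,6R,7S,8R)-3-benzoyloxy-8-(tert-butyldimethylsilyloxy)-13-(dimethylamino)germacra-1(10)E,4Z-dien-12,6-olide (C11 epimers)
Product: 35 (3S,6R,7S,8R)-3-benzoyloxy-8-(tert-butyldimethylsilyloxy)germacra-1(10)E,4Z,11(13)-trien-12,6-olide, via ammonium iodide 34 (not isolated)
Conditions: MeI, MeOH, rt; then aq. NaHCO3, CH2Cl2, rt
Reagents that add atoms: none
Why: exhaustive N-methylation followed by mild-base E1cB (Hofmann-type) elimination of trimethylamine unveils the exocyclic C11=C13 methylene.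

Step 21
Reactants: 35 (3S,6R,7S,8R)-3-benzoyloxy-8-(tert-butyldimethylsilyloxy)germacra-1(10)E,4Z,11(13)-trien-12,6-olide
Product: 36 (3S,6R,7R,8R)-3-benzoyloxy-8-hydroxygermacra-1(10)E,4Z,11(13)-trien-12,6-olide
Conditions: HF·pyridine, pyridine, THF, 0 °C → rt
Reagents that add atoms: none
Why: fluoride-mediated desilylation under buffered, weakly acidic conditions that the benzoate and the Michael-acceptor lactone tolerate.

Step 22
Reactants: 37 methyl (2Z)-2-methylbut-2-enoate (methyl angelate)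
Product: 38 (2Z)-2-methylbut-2-en-1-ol
Conditions: i-Bu2AlH (2.2 equiv), Et2O, −78 → 0 °C
Reagents that add atoms: none
Why: 1,2-hydride reduction of the enoate to the allylic alcohol at low temperature, which preserves the Z geometry.

Step 23
Reactants: 38 (2Z)-2-methylbut-2-en-1-ol
Product: 39 [(2S,3R)-2,3-dimethyloxiran-2-yl]methanol
Conditions: t-BuOOH, Ti(O-i-Pr)4 (10 mol %), L-(+)-diethyl tartrate (12 mol %), 4 Å MS, CH2Cl2, −20 °C
Reagents that add atoms: tert-butyl hydroperoxide, CC(C)(C)OO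
Why: Sharpless asymmetric epoxidation, in which the titanium–L-(+)-tartrate–peroxide complex delivers oxygen to the alkene face that gives the (2S,3R) epoxy alcohol, the Z geometry fixing hydroxymethyl and the C3 methyl cis.

Step 24
Reactants: 39 [(2S,3R)-2,3-dimethyloxiran-2-yl]methanol
Product: 40 (2R,3R)-2,3-dimethyloxirane-2-carboxylic acid
Conditions: RuCl3 (2 mol %), NaIO4, CCl4/MeCN/H2O, rt
Reagents that add atoms: water, O
Why: RuO4-catalysed oxidation of the primary epoxy alcohol to the carboxylic acid, the standard follow-up to a Sharpless epoxidation, which leaves the epoxide and both stereocentres intact.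

Step 25
Reactants: 36 (3S,6R,7R,8R)-3-benzoyloxy-8-hydroxygermacra-1(10)E,4Z,11(13)-trien-12,6-olide; 40 (2R,3R)-2,3-dimethyloxirane-2-carboxylic acid
Product: 42 (3S,6R,7R,8R)-3-benzoyloxy-8-[(2R,3R)-2,3-dimethyloxirane-2-carbonyloxy]germacra-1(10)E,4Z,11(13)-trien-12,6-olide, via mixed anhydride 41 (not isolated)
Conditions: 2,4,6-trichlorobenzoyl chloride, Et3N, THF, rt; then 36, DMAP, toluene, rt
Reagents that add atoms: none
Why: Yamaguchi esterification, in which the mixed trichlorobenzoic anhydride of the hindered epoxy acid acylates the secondary C8 alcohol under DMAP catalysis without touching either stereocentre of the acid.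

Step 26
Reactants: 42 (3S,6R,7R,8R)-3-benzoyloxy-8-[(2R,3R)-2,3-dimethyloxirane-2-carbonyloxy]germacra-1(10)E,4Z,11(13)-trien-12,6-olide
Product: 43 (1R,3S,6R,7R,8R,10R)-3-benzoyloxy-1,10-epoxy-8-[(2R,3R)-2,3-dimethyloxirane-2-carbonyloxy]germacra-4Z,11(13)-dien-12,6-olide (CNP0324463.6)
Conditions: mCPBA, NaHCO3, CH2Cl2, 0 °C
Reagents that add atoms: 3-chloroperoxybenzoic acid, OOC(=O)c1cccc(Cl)c1
Why: Prilezhaev epoxidation, in which the peracid attacks the only electron-rich alkene (C1=C10; C4=C5 is flanked by two acyloxy groups and C11=C13 is conjugated) from the outer face of the crown-like ten-membered ring, which should give the (1R,10R) trans-epoxide.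

**Compound list**
1 | (S)-2-{[(4-methoxybenzyl)oxy]methyl}oxirane | COc1ccc(COC[C@@H]2CO2)cc1 | starting material
2 | 1-propynyllithium | [Li]C#CC | starting material
3 | (2S)-1-[(4-methoxybenzyl)oxy]hex-4-yn-2-ol | CC#CC[C@H](O)COCc1ccc(OC)cc1 | intermediate
4 | triethyl{[(2S)-1-[(4-methoxybenzyl)oxy]hex-4-yn-2-yl]oxy}silane | CC#CC[C@H](O[Si](CC)(CC)CC)COCc1ccc(OC)cc1 | intermediate
5 | alkenylzirconocene chloride, chlorobis(cyclopentadienyl)[(2E,5S)-6-[(4-methoxybenzyl)oxy]-5-(triethylsilyloxy)hex-2-en-2-yl]zirconium (not isolated) | C/C(=C\C[C@H](O[Si](CC)(CC)CC)COCc1ccc(OC)cc1)[Zr](Cl)(C1C=CC=C1)C1C=CC=C1 | intermediate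
6 | triethyl{[(2S,4E)-5-iodo-1-[(4-methoxybenzyl)oxy]hex-4-en-2-yl]oxy}silane | C/C(I)=C\C[C@H](O[Si](CC)(CC)CC)COCc1ccc(OC)cc1 | intermediate
7 | (2S,4E)-5-iodo-2-(triethylsilyloxy)hex-4-en-1-ol | C/C(I)=C\C[C@H](O[Si](CC)(CC)CC)CO | intermediate
8 | (2S,4E)-5-iodo-2-(triethylsilyloxy)hex-4-enal | C/C(I)=C\C[C@H](O[Si](CC)(CC)CC)C=O | intermediate
9 | triethyl{[(3S,5E)-6-iodohept-5-en-1-yn-3-yl]oxy}silane | C/C(I)=C\C[C@H](O[Si](CC)(CC)CC)C#C | intermediate
10 | lithium acetylide of 9 (not isolated) | C/C(I)=C\C[C@H](O[Si](CC)(CC)CC)C#C[Li] | intermediate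
11 | triethyl{[(3S,5E)-6-iodo-1-(trimethylsilyl)hept-5-en-1-yn-3-yl]oxy}silane | C/C(I)=C\C[C@H](O[Si](CC)(CC)CC)C#C[Si](C)(C)C | intermediate
12 | ethyl (3S)-4-chloro-3-hydroxybutanoate | CCOC(=O)C[C@H](O)CCl | starting material
13 | ethyl [(2S)-oxiran-2-yl]acetate | CCOC(=O)C[C@H]1CO1 | intermediate
14 | alkenyllithium, C10–Li in place of C10–I of 11, geometry retained (not isolated) | C/C([Li])=C\C[C@H](O[Si](CC)(CC)CC)C#C[Si](C)(C)C | intermediate
15 | alkenylmagnesium bromide, C10–MgBr (not isolated) | C/C([Mg]Br)=C\C[C@H](O[Si](CC)(CC)CC)C#C[Si](C)(C)C | intermediate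
16 | ethyl (3R,5E,8S)-3-hydroxy-5-methyl-8-(triethylsilyloxy)-10-(trimethylsilyl)dec-5-en-9-ynoate | CCOC(=O)C[C@H](O)C/C(C)=C/C[C@H](O[Si](CC)(CC)CC)C#C[Si](C)(C)C | intermediate
17 | tert-butyl bromoacetate | CC(C)(C)OC(=O)CBr | starting material
18 | dilithium alkoxide–enolate of 16 (not isolated) | CCOC(O[Li])=C[C@H](O[Li])C/C(C)=C/C[C@H](O[Si](CC)(CC)CC)C#C[Si](C)(C)C | intermediate
19 | 4-tert-butyl 1-ethyl (2R)-2-[(1R,3E,6S)-1-hydroxy-3-methyl-6-(triethylsilyloxy)-8-(trimethylsilyl)oct-3-en-7-yn-1-yl]butanedioate | CCOC(=O)[C@H](CC(=O)OC(C)(C)C)[C@H](O)C/C(C)=C/C[C@H](O[Si](CC)(CC)CC)C#C[Si](C)(C)C | intermediate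
20 | 4-tert-butyl 1-ethyl (2R)-2-[(1R,3E,6S)-1-(tert-butyldimethylsilyloxy)-3-methyl-6-(triethylsilyloxy)-8-(trimethylsilyl)oct-3-en-7-yn-1-yl]butanedioate | CCOC(=O)[C@H](CC(=O)OC(C)(C)C)[C@H](O[Si](C)(C)C(C)(C)C)C/C(C)=C/C[C@H](O[Si](CC)(CC)CC)C#C[Si](C)(C)C | intermediate
21 | 4-tert-butyl 1-ethyl (2R)-2-[(1R,3E,6S)-1-(tert-butyldimethylsilyloxy)-8-iodo-3-methyl-6-(triethylsilyloxy)oct-3-en-7-yn-1-yl]butanedioate | CCOC(=O)[C@H](CC(=O)OC(C)(C)C)[C@H](O[Si](C)(C)C(C)(C)C)C/C(C)=C/C[C@H](O[Si](CC)(CC)CC)C#CI | intermediate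
22 | tert-butyl (3S,4R,6E,9S)-4-(tert-butyldimethylsilyloxy)-3-(hydroxymethyl)-11-iodo-6-methyl-9-(triethylsilyloxy)undec-6-en-10-ynoate | OC[C@H](CC(=O)OC(C)(C)C)[C@H](O[Si](C)(C)C(C)(C)C)C/C(C)=C/C[C@H](O[Si](CC)(CC)CC)C#CI | intermediate
23 | tert-butyl (3R,4R,6E,9S)-4-(tert-butyldimethylsilyloxy)-3-formyl-11-iodo-6-methyl-9-(triethylsilyloxy)undec-6-en-10-ynoate (open-chain iodoalkyne aldehyde) | CC(C)(C)OC(=O)C[C@@H](C=O)[C@H](O[Si](C)(C)C(C)(C)C)C/C(C)=C/C[C@H](O[Si](CC)(CC)CC)C#CI | intermediate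
24 | alkynylchromium dichloride, C5–CrCl2 in place of C5–I of 23 (not isolated) | CC(C)(C)OC(=O)C[C@@H](C=O)[C@H](O[Si](C)(C)C(C)(C)C)C/C(C)=C/C[C@H](O[Si](CC)(CC)CC)C#C[Cr](Cl)Cl | intermediate
25 | tert-butyl 2-[(1S,2S,5S,7E,10R)-10-(tert-butyldimethylsilyloxy)-2-hydroxy-8-methyl-5-(triethylsilyloxy)cyclodec-7-en-3-yn-1-yl]acetate (ten-membered cycloalkynol; germacrane 3S,6S,7S,8R) | CC(C)(C)OC(=O)C[C@H]1[C@H](O)C#C[C@@H](O[Si](CC)(CC)CC)C/C=C(\C)C[C@H]1O[Si](C)(C)C(C)(C)C | intermediate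
26 | C5 alkenylmagnesium bromide, C6 magnesium alkoxide (not isolated) | CC(C)(C)OC(=O)C[C@H]1[C@H](O[Mg]Br)/C([Mg]Br)=C(/C)[C@@H](O[Si](CC)(CC)CC)C/C=C(\C)C[C@H]1O[Si](C)(C)C(C)(C)C | intermediate
27 | tert-butyl 2-[(1S,2R,3Z,5S,7E,10R)-10-(tert-butyldimethylsilyloxy)-2-hydroxy-4,8-dimethyl-5-(triethylsilyloxy)cyclodeca-3,7-dien-1-yl]acetate | CC(C)(C)OC(=O)C[C@H]1[C@H](O)/C=C(/C)[C@@H](O[Si](CC)(CC)CC)C/C=C(\C)C[C@H]1O[Si](C)(C)C(C)(C)C | intermediate
28 | trimethylsilyl ester and C6 trimethylsilyl ether of 27 (not isolated) | C[Si](C)(C)OC(=O)C[C@H]1[C@H](O[Si](C)(C)C)/C=C(/C)[C@@H](O[Si](CC)(CC)CC)C/C=C(\C)C[C@H]1O[Si](C)(C)C(C)(C)C | intermediate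
29 | 3,6-dihydroxy acid with 8-OTBS (not isolated) | OC(=O)C[C@H]1[C@H](O)/C=C(/C)[C@@H](O)C/C=C(\C)C[C@H]1O[Si](C)(C)C(C)(C)C | intermediate
30 | (3S,6R,7S,8R)-8-(tert-butyldimethylsilyloxy)-3-hydroxy-13-norgermacra-1(10)E,4Z-dien-12,6-olide | O=C1O[C@@H]2/C=C(/C)[C@@H](O)C/C=C(\C)C[C@@H](O[Si](C)(C)C(C)(C)C)[C@H]2C1 | intermediate
31 | (3S,6R,7S,8R)-3-benzoyloxy-8-(tert-butyldimethylsilyloxy)-13-norgermacra-1(10)E,4Z-dien-12,6-olide | O=C1O[C@@H]2/C=C(/C)[C@@H](OC(=O)c3ccccc3)C/C=C(\C)C[C@@H](O[Si](C)(C)C(C)(C)C)[C@H]2C1 | intermediate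
32 | lithium enolate of 31 (not isolated) | [Li]OC=1O[C@@H]2/C=C(/C)[C@@H](OC(=O)c3ccccc3)C/C=C(\C)C[C@@H](O[Si](C)(C)C(C)(C)C)[C@H]2C=1 | intermediate
33 | (3S,6R,7S,8R)-3-benzoyloxy-8-(tert-butyldimethylsilyloxy)-13-(dimethylamino)germacra-1(10)E,4Z-dien-12,6-olide (C11 epimers) | CN(C)CC1C(=O)O[C@@H]2/C=C(/C)[C@@H](OC(=O)c3ccccc3)C/C=C(\C)C[C@@H](O[Si](C)(C)C(C)(C)C)[C@@H]12 | intermediate
34 | trimethylammonium iodide of 33 (not isolated) | C[N+](C)(C)CC1C(=O)O[C@@H]2/C=C(/C)[C@@H](OC(=O)c3ccccc3)C/C=C(\C)C[C@@H](O[Si](C)(C)C(C)(C)C)[C@@H]12.[I-] | intermediate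
35 | (3S,6R,7S,8R)-3-benzoyloxy-8-(tert-butyldimethylsilyloxy)germacra-1(10)E,4Z,11(13)-trien-12,6-olide | C=C1C(=O)O[C@@H]2/C=C(/C)[C@@H](OC(=O)c3ccccc3)C/C=C(\C)C[C@@H](O[Si](C)(C)C(C)(C)C)[C@@H]12 | intermediate
36 | (3S,6R,7R,8R)-3-benzoyloxy-8-hydroxygermacra-1(10)E,4Z,11(13)-trien-12,6-olide | C=C1C(=O)O[C@@H]2/C=C(/C)[C@@H](OC(=O)c3ccccc3)C/C=C(\C)C[C@@H](O)[C@@H]12 | intermediate
37 | methyl (2Z)-2-methylbut-2-enoate (methyl angelate) | C/C=C(/C)C(=O)OC | starting material
38 | (2Z)-2-methylbut-2-en-1-ol | C/C=C(/C)CO | intermediate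
39 | [(2S,3R)-2,3-dimethyloxiran-2-yl]methanol | OC[C@]1(C)O[C@@H]1C | intermediate
40 | (2R,3R)-2,3-dimethyloxirane-2-carboxylic acid | OC(=O)[C@]1(C)O[C@@H]1C | intermediate
41 | (2R,3R)-2,3-dimethyloxirane-2-carboxylic 2,4,6-trichlorobenzoic anhydride (not isolated) | Clc1cc(Cl)c(C(=O)OC(=O)[C@]2(C)O[C@@H]2C)c(Cl)c1 | intermediate
42 | (3S,6R,7R,8R)-3-benzoyloxy-8-[(2R,3R)-2,3-dimethyloxirane-2-carbonyloxy]germacra-1(10)E,4Z,11(13)-trien-12,6-olide | C=C1C(=O)O[C@@H]2/C=C(/C)[C@@H](OC(=O)c3ccccc3)C/C=C(\C)C[C@@H](OC(=O)[C@]3(C)O[C@@H]3C)[C@@H]12 | intermediate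
43 | (1R,3S,6R,7R,8R,10R)-3-benzoyloxy-1,10-epoxy-8-[(2R,3R)-2,3-dimethyloxirane-2-carbonyloxy]germacra-4Z,11(13)-dien-12,6-olide (CNP0324463.6) | C=C1C(=O)O[C@@H]2/C=C(/C)[C@@H](OC(=O)c3ccccc3)C[C@H]3O[C@]3(C)C[C@@H](OC(=O)[C@]3(C)O[C@@H]3C)[C@@H]12 | target

**Step count and risks**
Total steps: 26. Longest linear sequence: 22 (steps 1–7, 9–21, 25, 26).

Step 15. Process at risk: the ring-forming tether, rather than C7, may decide which carbonyl face the alkynylchromium reaches, so the alcohol could form as a mixture of C6 epimers. The fallback sets C6 by reagent-controlled reduction instead of by the ring closure. Setting out from 25 (as the epimer mixture), oxidation with Dess–Martin periodinane (pyridine, CH2Cl2, 0 °C) should give the cyclic ynone tert-butyl 2-[(1R,5S,7E,10R)-10-(tert-butyldimethylsilyloxy)-8-methyl-2-oxo-5-(triethylsilyloxy)cyclodec-7-en-3-yn-1-yl]acetate F1. Noyori transfer hydrogenation with RuCl[(S,S)-TsDPEN](p-cymene) in i-PrOH under base-free conditions, where the alkyne takes the place of the aryl group, should deliver the 6S alcohol, and the route is rejoined at 25.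

Step 16. Process at risk: the Grignard reagent may attack the tert-butyl ester, or the C6 magnesium alkoxide may lactonise onto it before carbometalation is complete, and addition at the silyloxy-flanked C4 may be slow. The fallback brings the methyl in by cross-coupling after a syn hydrometalation. Setting out from 25, the conditions of step 17 (Me3SiOTf, 2,6-lutidine; then MeOH, PPTS) should give the hydroxy lactone cycloalkyne (3S,6S,7S,8R)-8-(tert-butyldimethylsilyloxy)-3-hydroxy-13-norgermacr-1(10)E-en-4-yn-12,6-olide F2. Syn hydrostannation with Bu3SnH and catalytic Pd(PPh3)4 (zerovalent palladium, THF, 0 °C) should place tin on C4, next to the free C3 hydroxyl and away from the more hindered C6 side, giving the C4 tributylstannyl alkene F3. Iododestannylation (I2, CH2Cl2, 0 °C) gives the C4 vinyl iodide F4, and Negishi coupling with MeZnCl and Pd(PPh3)4 in THF rejoins the route at 30.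

Step 26. Process at risk: poor facial selectivity of the peracid on the flexible ten-membered ring, or acid-induced transannular opening of the new epoxide. The fallback sets the epoxide by reagent control one stage earlier, under buffered basic conditions. Setting out from 36, Shi epoxidation with the D-fructose-derived ketone (KHSO5 as its triple salt, K2CO3, MeCN/dimethoxymethane/aqueous buffer, 0 °C) is used. Its spiro transition state delivers oxygen to the face of an E trisubstituted alkene that corresponds to the (1R,10R) epoxide, and should give the epoxy alcohol (1R,3S,6R,7R,8R,10R)-3-benzoyloxy-1,10-epoxy-8-hydroxygermacra-4Z,11(13)-dien-12,6-olide F5. Yamaguchi esterification with 40 under the conditions of step 25 rejoins the route at 43.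

**Further compounds**
F1 | step 15 | tert-butyl 2-[(1R,5S,7E,10R)-10-(tert-butyldimethylsilyloxy)-8-methyl-2-oxo-5-(triethylsilyloxy)cyclodec-7-en-3-yn-1-yl]acetate | CC(C)(C)OC(=O)C[C@H]1C(=O)C#C[C@@H](O[Si](CC)(CC)CC)C/C=C(\C)C[C@H]1O[Si](C)(C)C(C)(C)C
F2 | step 16 | (3S,6S,7S,8R)-8-(tert-butyldimethylsilyloxy)-3-hydroxy-13-norgermacr-1(10)E-en-4-yn-12,6-olide | O=C1O[C@@H]2C#C[C@@H](O)C/C=C(\C)C[C@@H](O[Si](C)(C)C(C)(C)C)[C@H]2C1
F3 | step 16 | (3S,6S,7S,8R)-8-(tert-butyldimethylsilyloxy)-3-hydroxy-4-(tributylstannyl)-13,15-dinorgermacra-1(10)E,4E-dien-12,6-olide | O=C1O[C@@H]2/C=C(/[Sn](CCCC)(CCCC)CCCC)[C@@H](O)C/C=C(\C)C[C@@H](O[Si](C)(C)C(C)(C)C)[C@H]2C1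
F4 | step 16 | (3S,6S,7S,8R)-8-(tert-butyldimethylsilyloxy)-3-hydroxy-4-iodo-13,15-dinorgermacra-1(10)E,4E-dien-12,6-olide | O=C1O[C@@H]2/C=C(/I)[C@@H](O)C/C=C(\C)C[C@@H](O[Si](C)(C)C(C)(C)C)[C@H]2C1
F5 | step 26 | (1R,3S,6R,7R,8R,10R)-3-benzoyloxy-1,10-epoxy-8-hydroxygermacra-4Z,11(13)-dien-12,6-olide | C=C1C(=O)O[C@@H]2/C=C(/C)[C@@H](OC(=O)c3ccccc3)C[C@H]3O[C@]3(C)C[C@@H](O)[C@@H]12
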